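## Retrosynthetic overview

Numbering used below: C1 lactone C=O, C2 (Me), C3 ketone, C4 (OH, CH2OH), C5, C6=C7 (6-Me), C8 (Me), C9, C10 (=CH2), C11=C12 (12-Me), C13 (Et, ring O).

1. Target ⇐ bis-silyl ether 34 by global desilylation; the only ring (14-membered lactone) is closed one step earlier by intramolecular Stille coupling C10–C11.
2. Seco ester 33 ⇐ propanoate aldol and oxidation (C2–C3) between stannyl propanoate 30 (fragment A: C11–C13 plus C1–C2) and aldehyde 20 (fragment B: C3–C10).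
3. Fragment B: C4 by Sharpless epoxidation and regioselective opening; C5–C6 by allyl–vinyl Stille; C6=C7 by Zhao–Wittig; C8 by an ene-reductase reduction (first stereocentre); C10 bromide from an alkyne.
4. Fragment A: C13 by Noyori transfer hydrogenation of an ynone; Z-C11=C12 by anti-carbomagnesiation and iodination.

Assumption: C2 lies between two carbonyls and is configurationally labile; the (2R) epimer of the target is taken to be the thermodynamically preferred one in the 14-membered ring and is set by equilibration in the last step.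

## Route

Step 1
Reactants: 1 methyl 2-(hydroxymethyl)prop-2-enoate
Product: 2 methyl (2R)-3-hydroxy-2-methylpropanoate
Conditions: ene-reductase (flavin-dependent, Old Yellow Enzyme family), NAD+ (cat.), formate dehydrogenase, HCO2Na, phosphate buffer pH 7.5, 30 °C
Reagents that add atoms: none
Why: The ene-reductase transfers hydride from reduced flavin to the CH2 terminus and a proton to C2 of the activated acrylate on one enantioface (asymmetric biocatalytic C=C reduction), setting the first stereocentre (future C8) as R.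

Step 2
Reactants: 2 methyl (2R)-3-hydroxy-2-methylpropanoate
Product: 3 methyl (2R)-3-[(tert-butyldiphenylsilyl)oxy]-2-methylpropanoate
Conditions: t-BuPh2SiCl, imidazole, DMF, 0 °C → rt
Reagents that add atoms: tert-butyl(chloro)diphenylsilane CC(C)(C)[Si](Cl)(c1ccccc1)c1ccccc1
Why: Silylation of the primary alcohol masks the future C7 oxygen with a group that withstands hydride, acetylide and alane chemistry and leaves the stereocentre untouched.

Step 3
Reactants: 3 methyl (2R)-3-[(tert-butyldiphenylsilyl)oxy]-2-methylpropanoate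
Product: 4 (2S)-3-[(tert-butyldiphenylsilyl)oxy]-2-methylpropan-1-ol
Conditions: i-Bu2AlH (2.2 equiv), CH2Cl2, −78 → 0 °C; aq. potassium sodium tartrate
Reagents that add atoms: none
Why: Hydride reduction of the ester gives the primary alcohol (future C9) without epimerisation, the descriptor changing only through CIP priorities.

Step 4
Reactants: 4 (2S)-3-[(tert-butyldiphenylsilyl)oxy]-2-methylpropan-1-ol
Product: 5 tert-butyl{[(2R)-3-iodo-2-methylpropyl]oxy}diphenylsilane
Conditions: I2, PPh3, imidazole, CH2Cl2, 0 °C → rt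
Reagents that add atoms: iodine [I][I]
Why: Appel-type iodination displaces an alkoxyphosphonium group by iodide in an SN2 reaction at a carbon that is not the stereocentre.

Step 5
Reactants: 5 tert-butyl{[(2R)-3-iodo-2-methylpropyl]oxy}diphenylsilane
Product: 6 tert-butyl{[(2S)-2-methylpent-4-yn-1-yl]oxy}diphenylsilane
Conditions: LiC≡CH·H2NCH2CH2NH2, DMSO, 10 °C → rt
Reagents that add atoms: lithium acetylide (ethylenediamine complex) [Li]C#C
Why: SN2 alkylation of lithium acetylide by the primary iodide in a dipolar aprotic solvent installs C10 and the future exo-methylene carbon.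

Step 6
Reactants: 6 tert-butyl{[(2S)-2-methylpent-4-yn-1-yl]oxy}diphenylsilane
Product: 8 {[(2S)-4-bromo-2-methylpent-4-en-1-yl]oxy}(tert-butyl)diphenylsilane, via alkenylalane 7 (not isolated)
Conditions: NiCl2(dppp) (3 mol%), i-Bu2AlH (1.3 equiv), THF, 0 → 22 °C; then N-bromosuccinimide, 0 °C
Reagents that add atoms: N-bromosuccinimide O=C1CCC(=O)N1Br
Why: Nickel-catalysed Markovnikov (α-selective) hydroalumination places aluminium on the internal alkyne carbon and the carbon–aluminium bond is then brominated, giving the 1,1-disubstituted vinyl bromide needed for the ring closure.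

Step 7
Reactants: 8 {[(2S)-4-bromo-2-methylpent-4-en-1-yl]oxy}(tert-butyl)diphenylsilane
Product: 9 (2S)-4-bromo-2-methylpent-4-en-1-ol
Conditions: Bu4NF, THF, 0 °C → rt
Reagents that add atoms: none
Why: Fluoride-mediated desilylation frees the primary alcohol without touching the vinyl bromide.

Step 8
Reactants: 9 (2S)-4-bromo-2-methylpent-4-en-1-ol
Product: 10 (2S)-4-bromo-2-methylpent-4-enal
Conditions: Dess–Martin periodinane, NaHCO3, CH2Cl2, 0 °C → rt (used crude at once)
Reagents that add atoms: none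
Why: Dess–Martin oxidation under buffered non-basic conditions gives the α-stereogenic aldehyde without epimerisation.

Step 9
Reactants: 10 (2S)-4-bromo-2-methylpent-4-enal
Product: 11 (4S,5Z)-2-bromo-6-iodo-4-methylhepta-1,5-diene
Conditions: EtPPh3I, n-BuLi, THF, rt; I2, −78 °C; NaN(SiMe3)2, −20 °C; then 10, −78 °C → rt
Reagents that add atoms: ethyltriphenylphosphonium iodide CC[P+](c1ccccc1)(c1ccccc1)c1ccccc1.[I-]; iodine [I][I]
Why: Zhao–Wittig olefination with the α-iodo ylide gives the trisubstituted vinyl iodide with iodine cis to the chain (Z), which fixes the C6=C7 geometry.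

Step 10
Reactants: 12 2-methylprop-2-en-1-ol
Product: 14 2-[(tributylstannyl)methyl]prop-2-en-1-ol, via dilithio alkoxide 13 (not isolated)
Conditions: n-BuLi (2.2 equiv), TMEDA, Et2O/hexane, 0 °C → rt; then Bu3SnCl, −78 °C → rt
Reagents that add atoms: tributyltin chloride CCCC[Sn](Cl)(CCCC)CCCC
Why: Allylic deprotonation of the lithium alkoxide gives a dianion that is trapped on carbon by the tin electrophile (directed allylic metalation and stannylation).

Step 11
Reactants: 11 (4S,5Z)-2-bromo-6-iodo-4-methylhepta-1,5-diene; 14 2-[(tributylstannyl)methyl]prop-2-en-1-ol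
Product: 15 (4Z,6S)-8-bromo-4,6-dimethyl-2-methylidenenona-4,8-dien-1-ol
Conditions: Pd2(dba)3 (5 mol%), AsPh3 (40 mol%), DMF, 40 °C
Reagents that add atoms: none
Why: In this Stille coupling zerovalent palladium inserts into the vinyl iodide much faster than into the 2-bromoalkene, and the symmetric allyl group is transferred from tin with retention of the Z olefin, forming C5–C6.

Step 12
Reactants: 15 (4Z,6S)-8-bromo-4,6-dimethyl-2-methylidenenona-4,8-dien-1-ol
Product: 16 {(2S)-2-[(2Z,4S)-6-bromo-2,4-dimethylhepta-2,6-dien-1-yl]oxiran-2-yl}methanol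
Conditions: Ti(OiPr)4 (10 mol%), (2R,3R)-(+)-diethyl tartrate (12 mol%), t-BuOOH, 4 Å molecular sieves, CH2Cl2, −20 °C
Reagents that add atoms: tert-butyl hydroperoxide CC(C)(C)OO
Why: Sharpless asymmetric epoxidation is directed by the allylic hydroxyl (the other alkenes are not allylic alcohols), and the (+)-tartrate catalyst delivers oxygen to the face that gives the (S)-epoxide, setting C4.

Step 13
Reactants: 16 {(2S)-2-[(2Z,4S)-6-bromo-2,4-dimethylhepta-2,6-dien-1-yl]oxiran-2-yl}methanol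
Product: 17 (2S,4Z,6S)-8-bromo-2-hydroxy-2-(hydroxymethyl)-4,6-dimethylnona-4,8-dien-1-yl 2,2-dimethylpropanoate
Conditions: Ti(OiPr)4 (1.5 equiv), Me3CCO2H (1.5 equiv), CH2Cl2, rt
Reagents that add atoms: pivalic acid CC(C)(C)C(O)=O
Why: In the titanium-chelated epoxy alcohol (Sharpless regioselective epoxide opening) pivalate attacks the unhindered CH2 terminus, so the C4–O bond and configuration are kept, the two CH2O arms become different, and the bulky ester resists acyl migration.

Step 14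
Reactants: 17 (2S,4Z,6S)-8-bromo-2-hydroxy-2-(hydroxymethyl)-4,6-dimethylnona-4,8-dien-1-yl 2,2-dimethylpropanoate
Product: 18 (2R,4Z,6S)-8-bromo-4,6-dimethyl-2-[(triethylsilyl)oxy]-2-{[(triethylsilyl)oxy]methyl}nona-4,8-dien-1-yl 2,2-dimethylpropanoate
Conditions: Et3SiOTf (2.6 equiv), 2,6-lutidine, CH2Cl2, −78 → 0 °C
Reagents that add atoms: triethylsilyl trifluoromethanesulfonate CC[Si](CC)(CC)OS(=O)(=O)C(F)(F)F
Why: Silyl triflate silylation caps both the primary and the hindered tertiary hydroxyl, the descriptor changing only through CIP priorities.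

Step 15
Reactants: 18 (2R,4Z,6S)-8-bromo-4,6-dimethyl-2-[(triethylsilyl)oxy]-2-{[(triethylsilyl)oxy]methyl}nona-4,8-dien-1-yl 2,2-dimethylpropanoate
Product: 19 (2R,4Z,6S)-8-bromo-4,6-dimethyl-2-[(triethylsilyl)oxy]-2-{[(triethylsilyl)oxy]methyl}nona-4,8-dien-1-ol
Conditions: i-Bu2AlH (2.5 equiv), CH2Cl2, −78 °C; aq. potassium sodium tartrate
Reagents that add atoms: none
Why: Reductive cleavage of the pivalate by the aluminium hydride unveils the future C3 alcohol while the silyl ethers and the vinyl bromide are inert.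

Step 16
Reactants: 19 (2R,4Z,6S)-8-bromo-4,6-dimethyl-2-[(triethylsilyl)oxy]-2-{[(triethylsilyl)oxy]methyl}nona-4,8-dien-1-ol
Product: 20 (2S,4Z,6S)-8-bromo-4,6-dimethyl-2-[(triethylsilyl)oxy]-2-{[(triethylsilyl)oxy]methyl}nona-4,8-dienal
Conditions: Dess–Martin periodinane, NaHCO3, CH2Cl2, 0 °C → rt
Reagents that add atoms: none
Why: Dess–Martin oxidation gives the C3 aldehyde, which has no α-hydrogen and therefore cannot epimerise or enolise.

Step 17
Reactants: 21 bis(trimethylsilyl)acetylene; 22 propanoyl chloride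
Product: 23 1-(trimethylsilyl)pent-1-yn-3-one
Conditions: AlCl3, CH2Cl2, 0 °C
Reagents that add atoms: none
Why: Friedel–Crafts-type acylative desilylation (electrophilic ipso substitution at the silyl alkyne) gives the silyl ynone.

Step 18
Reactants: 23 1-(trimethylsilyl)pent-1-yn-3-one
Product: 24 (3S)-1-(trimethylsilyl)pent-1-yn-3-ol
Conditions: Ru[(S,S)-TsNCH(Ph)CH(Ph)NH](p-cymene) (0.5 mol%), i-PrOH, rt
Reagents that add atoms: none
Why: In this Noyori asymmetric transfer hydrogenation the (S,S)-diamine ruthenium hydride distinguishes alkynyl from ethyl and delivers hydride to one carbonyl face, setting C13 as S.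

Step 19
Reactants: 24 (3S)-1-(trimethylsilyl)pent-1-yn-3-ol
Product: 25 (3S)-pent-1-yn-3-ol
Conditions: K2CO3 (cat.), MeOH, 0 °C → rt
Reagents that add atoms: none
Why: Base-catalysed methanolysis cleaves the alkynyl carbon–silicon bond without affecting the carbinol centre.

Step 20
Reactants: 25 (3S)-pent-1-yn-3-ol
Product: 27 (1Z,3S)-1-iodo-2-methylpent-1-en-3-ol, via alkenylmagnesium alkoxide 26 (not isolated)
Conditions: MeMgBr (3 equiv), CuI (10 mol%), THF, −10 °C → rt; then I2, −20 °C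
Reagents that add atoms: methylmagnesium bromide C[Mg]Br; iodine [I][I]
Why: Copper-catalysed anti-carbomagnesiation of the propargylic alkoxide (Duboudin reaction) adds methyl to C12 and magnesium to C11 cis to the alkoxide, and iodinolysis with retention gives the Z vinyl iodide.

Step 21
Reactants: 27 (1Z,3S)-1-iodo-2-methylpent-1-en-3-ol
Product: 29 (1Z,3S)-2-methyl-1-(tributylstannyl)pent-1-en-3-ol, via dilithio alkenyl alkoxide 28 (not isolated)
Conditions: t-BuLi (3.1 equiv), Et2O, −78 °C; then Bu3SnCl (1.1 equiv), −78 °C → rt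
Reagents that add atoms: tributyltin chloride CCCC[Sn](Cl)(CCCC)CCCC
Why: Iodine–lithium exchange on the lithium alkoxide gives a configurationally stable Z-alkenyllithium that is stannylated with retention.

Step 22
Reactants: 29 (1Z,3S)-2-methyl-1-(tributylstannyl)pent-1-en-3-ol; 22 propanoyl chloride
Product: 30 (1Z,3S)-2-methyl-1-(tributylstannyl)pent-1-en-3-yl propanoate
Conditions: pyridine, DMAP (cat.), CH2Cl2, 0 °C
Reagents that add atoms: none
Why: Acylation of the secondary alcohol installs C1, C2 and the C2 methyl as the propanoate, which also protects the C13 oxygen as the future lactone.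

Step 23
Reactants: 30 (1Z,3S)-2-methyl-1-(tributylstannyl)pent-1-en-3-yl propanoate; 20 (2S,4Z,6S)-8-bromo-4,6-dimethyl-2-[(triethylsilyl)oxy]-2-{[(triethylsilyl)oxy]methyl}nona-4,8-dienal
Product: 32 (1Z,3S)-2-methyl-1-(tributylstannyl)pent-1-en-3-yl (4S,6Z,8S)-10-bromo-3-hydroxy-2,6,8-trimethyl-4-[(triethylsilyl)oxy]-4-{[(triethylsilyl)oxy]methyl}undeca-6,10-dienoate (C2/C3 epimer mixture), via lithium enolate 31 (not isolated)
Conditions: LiN(i-Pr)2, THF, −78 °C; then 20, −78 °C; AcOH quench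
Reagents that add atoms: none
Why: Lithium ester enolate aldol addition to the non-enolisable aldehyde forms C2–C3, and the new C2 and C3 centres need no control because C3 is oxidised next and C2 is equilibrated at the end.

Step 24
Reactants: 32 (1Z,3S)-2-methyl-1-(tributylstannyl)pent-1-en-3-yl (4S,6Z,8S)-10-bromo-3-hydroxy-2,6,8-trimethyl-4-[(triethylsilyl)oxy]-4-{[(triethylsilyl)oxy]methyl}undeca-6,10-dienoate (C2/C3 epimer mixture)
Product: 33 (1Z,3S)-2-methyl-1-(tributylstannyl)pent-1-en-3-yl (4S,6Z,8S)-10-bromo-2,6,8-trimethyl-3-oxo-4-[(triethylsilyl)oxy]-4-{[(triethylsilyl)oxy]methyl}undeca-6,10-dienoate (C2 epimers)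
Conditions: Dess–Martin periodinane, NaHCO3, CH2Cl2, 0 °C → rt
Reagents that add atoms: none
Why: Dess–Martin oxidation of the β-hydroxy ester gives the β-keto ester under buffered conditions that spare the vinylstannane and the silyl ethers.

Step 25
Reactants: 33 (1Z,3S)-2-methyl-1-(tributylstannyl)pent-1-en-3-yl (4S,6Z,8S)-10-bromo-2,6,8-trimethyl-3-oxo-4-[(triethylsilyl)oxy]-4-{[(triethylsilyl)oxy]methyl}undeca-6,10-dienoate (C2 epimers)
Product: 34 (5S,7Z,9S,12Z,14S)-14-ethyl-3,7,9,13-tetramethyl-11-methylidene-5-[(triethylsilyl)oxy]-5-{[(triethylsilyl)oxy]methyl}-1-oxacyclotetradeca-7,12-diene-2,4-dione (C3 epimers by ring numbering)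
Conditions: Pd2(dba)3 (10 mol%), AsPh3 (80 mol%), i-Pr2NEt, DMF (1 mM), 60 °C
Reagents that add atoms: none
Why: Intramolecular Stille coupling of the 2-bromoalkene with the Z-alkenylstannane at high dilution closes the 14-membered ring and creates the 2-substituted 1,3-diene with retention of olefin geometry.

Step 26
Reactants: 34 (5S,7Z,9S,12Z,14S)-14-ethyl-3,7,9,13-tetramethyl-11-methylidene-5-[(triethylsilyl)oxy]-5-{[(triethylsilyl)oxy]methyl}-1-oxacyclotetradeca-7,12-diene-2,4-dione (C3 epimers by ring numbering)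
Product: 35 (3R,5S,7Z,9S,12Z,14S)-14-ethyl-5-hydroxy-5-(hydroxymethyl)-3,7,9,13-tetramethyl-11-methylidene-1-oxacyclotetradeca-7,12-diene-2,4-dione
Conditions: HF·pyridine, pyridine, THF, 0 °C → rt
Reagents that add atoms: none
Why: Fluoride-mediated global desilylation frees the diol under buffered mildly acidic conditions, and the centre between the two carbonyls (C2) equilibrates through the enol to the assumed more stable 2R epimer.

## Compound list

1 | methyl 2-(hydroxymethyl)prop-2-enoate | C=C(CO)C(=O)OC | starting material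
2 | methyl (2R)-3-hydroxy-2-methylpropanoate | OC[C@@H](C)C(=O)OC | intermediate
3 | methyl (2R)-3-[(tert-butyldiphenylsilyl)oxy]-2-methylpropanoate | CC(C)(C)[Si](c1ccccc1)(c1ccccc1)OC[C@@H](C)C(=O)OC | intermediate
4 | (2S)-3-[(tert-butyldiphenylsilyl)oxy]-2-methylpropan-1-ol | CC(C)(C)[Si](c1ccccc1)(c1ccccc1)OC[C@@H](C)CO | intermediate
5 | tert-butyl{[(2R)-3-iodo-2-methylpropyl]oxy}diphenylsilane | CC(C)(C)[Si](c1ccccc1)(c1ccccc1)OC[C@@H](C)C[I] | intermediate
6 | tert-butyl{[(2S)-2-methylpent-4-yn-1-yl]oxy}diphenylsilane | CC(C)(C)[Si](c1ccccc1)(c1ccccc1)OC[C@@H](C)CC#C | intermediate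
7 | {(4S)-5-[(tert-butyldiphenylsilyl)oxy]-4-methylpent-1-en-2-yl}bis(2-methylpropyl)alane (alkenylalane, formed in the flask) | CC(C)(C)[Si](c1ccccc1)(c1ccccc1)OC[C@@H](C)CC(=C)[Al](CC(C)C)CC(C)C | intermediate
8 | {[(2S)-4-bromo-2-methylpent-4-en-1-yl]oxy}(tert-butyl)diphenylsilane | CC(C)(C)[Si](c1ccccc1)(c1ccccc1)OC[C@@H](C)CC(Br)=C | intermediate
9 | (2S)-4-bromo-2-methylpent-4-en-1-ol | OC[C@@H](C)CC(Br)=C | intermediate
10 | (2S)-4-bromo-2-methylpent-4-enal | O=C[C@@H](C)CC(Br)=C | intermediate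
11 | (4S,5Z)-2-bromo-6-iodo-4-methylhepta-1,5-diene | [I]/C(C)=C\[C@@H](C)CC(Br)=C | intermediate
12 | 2-methylprop-2-en-1-ol | CC(=C)CO | starting material
13 | lithium 2-(lithiomethyl)prop-2-en-1-olate (dilithio alkoxide, formed in the flask) | [Li]CC(=C)CO[Li] | intermediate
14 | 2-[(tributylstannyl)methyl]prop-2-en-1-ol | CCCC[Sn](CCCC)(CCCC)CC(=C)CO | intermediate
15 | (4Z,6S)-8-bromo-4,6-dimethyl-2-methylidenenona-4,8-dien-1-ol | C=C(CO)C/C(C)=C\[C@@H](C)CC(Br)=C | intermediate
16 | {(2S)-2-[(2Z,4S)-6-bromo-2,4-dimethylhepta-2,6-dien-1-yl]oxiran-2-yl}methanol | OC[C@]1(CO1)C/C(C)=C\[C@@H](C)CC(Br)=C | intermediate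
17 | (2S,4Z,6S)-8-bromo-2-hydroxy-2-(hydroxymethyl)-4,6-dimethylnona-4,8-dien-1-yl 2,2-dimethylpropanoate | OC[C@](O)(COC(=O)C(C)(C)C)C/C(C)=C\[C@@H](C)CC(Br)=C | intermediate
18 | (2R,4Z,6S)-8-bromo-4,6-dimethyl-2-[(triethylsilyl)oxy]-2-{[(triethylsilyl)oxy]methyl}nona-4,8-dien-1-yl 2,2-dimethylpropanoate | CC[Si](CC)(CC)OC[C@](O[Si](CC)(CC)CC)(COC(=O)C(C)(C)C)C/C(C)=C\[C@@H](C)CC(Br)=C | intermediate
19 | (2R,4Z,6S)-8-bromo-4,6-dimethyl-2-[(triethylsilyl)oxy]-2-{[(triethylsilyl)oxy]methyl}nona-4,8-dien-1-ol | CC[Si](CC)(CC)OC[C@](O[Si](CC)(CC)CC)(CO)C/C(C)=C\[C@@H](C)CC(Br)=C | intermediate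
20 | (2S,4Z,6S)-8-bromo-4,6-dimethyl-2-[(triethylsilyl)oxy]-2-{[(triethylsilyl)oxy]methyl}nona-4,8-dienal | CC[Si](CC)(CC)OC[C@](O[Si](CC)(CC)CC)(C=O)C/C(C)=C\[C@@H](C)CC(Br)=C | intermediate
21 | bis(trimethylsilyl)acetylene | C[Si](C)(C)C#C[Si](C)(C)C | starting material
22 | propanoyl chloride | CCC(Cl)=O | starting material
23 | 1-(trimethylsilyl)pent-1-yn-3-one | CCC(=O)C#C[Si](C)(C)C | intermediate
24 | (3S)-1-(trimethylsilyl)pent-1-yn-3-ol | C[Si](C)(C)C#C[C@H](CC)O | intermediate
25 | (3S)-pent-1-yn-3-ol | C#C[C@H](CC)O | intermediate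
26 | bromomagnesium (1Z,3S)-1-(bromomagnesio)-2-methylpent-1-en-3-olate (alkenylmagnesium alkoxide, formed in the flask) | Br[Mg]/C=C(/C)[C@H](CC)O[Mg]Br | intermediate
27 | (1Z,3S)-1-iodo-2-methylpent-1-en-3-ol | [I]/C=C(/C)[C@H](CC)O | intermediate
28 | lithium (1Z,3S)-1-lithio-2-methylpent-1-en-3-olate (dilithio alkenyl alkoxide, formed in the flask) | [Li]/C=C(/C)[C@H](CC)O[Li] | intermediate
29 | (1Z,3S)-2-methyl-1-(tributylstannyl)pent-1-en-3-ol | CCCC[Sn](CCCC)(CCCC)/C=C(/C)[C@H](CC)O | intermediate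
30 | (1Z,3S)-2-methyl-1-(tributylstannyl)pent-1-en-3-yl propanoate | CCCC[Sn](CCCC)(CCCC)/C=C(/C)[C@H](CC)OC(=O)CC | intermediate
31 | lithium 1-{[(1Z,3S)-2-methyl-1-(tributylstannyl)pent-1-en-3-yl]oxy}prop-1-en-1-olate (lithium enolate, formed in the flask) | CCCC[Sn](CCCC)(CCCC)/C=C(/C)[C@H](CC)OC(O[Li])=CC | intermediate
32 | (1Z,3S)-2-methyl-1-(tributylstannyl)pent-1-en-3-yl (4S,6Z,8S)-10-bromo-3-hydroxy-2,6,8-trimethyl-4-[(triethylsilyl)oxy]-4-{[(triethylsilyl)oxy]methyl}undeca-6,10-dienoate (C2/C3 epimer mixture) | CCCC[Sn](CCCC)(CCCC)/C=C(/C)[C@H](CC)OC(=O)C(C)C(O)[C@@](O[Si](CC)(CC)CC)(CO[Si](CC)(CC)CC)C/C(C)=C\[C@@H](C)CC(Br)=C | intermediate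
33 | (1Z,3S)-2-methyl-1-(tributylstannyl)pent-1-en-3-yl (4S,6Z,8S)-10-bromo-2,6,8-trimethyl-3-oxo-4-[(triethylsilyl)oxy]-4-{[(triethylsilyl)oxy]methyl}undeca-6,10-dienoate (C2 epimers) | CCCC[Sn](CCCC)(CCCC)/C=C(/C)[C@H](CC)OC(=O)C(C)C(=O)[C@@](O[Si](CC)(CC)CC)(CO[Si](CC)(CC)CC)C/C(C)=C\[C@@H](C)CC(Br)=C | intermediate
34 | (5S,7Z,9S,12Z,14S)-14-ethyl-3,7,9,13-tetramethyl-11-methylidene-5-[(triethylsilyl)oxy]-5-{[(triethylsilyl)oxy]methyl}-1-oxacyclotetradeca-7,12-diene-2,4-dione (C3 epimers by ring numbering) | C=C1/C=C(/C)[C@H](CC)OC(=O)C(C)C(=O)[C@@](O[Si](CC)(CC)CC)(CO[Si](CC)(CC)CC)C/C(C)=C\[C@@H](C)C1 | intermediate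
35 | (3R,5S,7Z,9S,12Z,14S)-14-ethyl-5-hydroxy-5-(hydroxymethyl)-3,7,9,13-tetramethyl-11-methylidene-1-oxacyclotetradeca-7,12-diene-2,4-dione (CNP0240796.3) | C=C1/C=C(/C)[C@H](CC)OC(=O)[C@H](C)C(=O)[C@@](O)(CO)C/C(C)=C\[C@@H](C)C1 | target

## Summary

Total step count: 26.
Longest linear sequence: 19 steps (steps 1–9, 11–16, 23–26).

Three steps most likely to fail, each with a fallback:

Step 6 (α-selective hydroalumination and bromination). The risk is formation of the linear β-alane or protonation instead of bromination. The fallback builds the 2-bromoalkene from a vinylsilane instead of the alkyne; it sets out from iodide 5 and comes back to the route at 8. Iodide 5 is coupled with (1-(trimethylsilyl)vinyl)magnesium bromide under Li2CuCl4 catalysis (THF, 0 °C) to give tert-butyl{[(2S)-2-methyl-4-(trimethylsilyl)pent-4-en-1-yl]oxy}diphenylsilane F1. Bromine addition (CH2Cl2, −78 °C) gives tert-butyl{[(2S)-4,5-dibromo-2-methyl-4-(trimethylsilyl)pentyl]oxy}diphenylsilane F2. NaOMe in MeOH then eliminates the silyl group and the primary bromide (bromodesilylation) to return 8.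

Step 13 (titanium-mediated pivalate opening). The risk is attack at the tertiary epoxide carbon or acyl migration between the two primary arms, either of which would erode the C4 configuration. The fallback caps the primary hydroxyl before the epoxide is opened, so no migration partner exists and only SN2 attack at CH2 is possible; it sets out from 16 and comes back at 18. Epoxy alcohol 16 is silylated (Et3SiCl, imidazole, CH2Cl2) to {[(2R)-2-[(2Z,4S)-6-bromo-2,4-dimethylhepta-2,6-dien-1-yl]oxiran-2-yl]methoxy}triethylsilane F3. The epoxide is opened with CsO2CCMe3 buffered by Me3CCO2H (DMF, 70 °C) to (2R,4Z,6S)-8-bromo-2-hydroxy-4,6-dimethyl-2-{[(triethylsilyl)oxy]methyl}nona-4,8-dien-1-yl 2,2-dimethylpropanoate F4. Silylation of the tertiary hydroxyl (Et3SiOTf, 2,6-lutidine) gives 18.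

Step 25 (macrocyclic Stille coupling). The risk is slow oxidative addition of the 2-bromoalkene and oligomerisation at high dilution. The fallback closes the ring by lactonisation and makes the diene intermolecularly; it sets out from aldehyde 20 (with stannyl alcohol 29 as partner) and comes back at 34. The lithium enolate of S-tert-butyl propanethioate (LiN(i-Pr)2, THF, −78 °C) is added to 20 to give S-tert-butyl (4S,6Z,8S)-10-bromo-3-hydroxy-2,6,8-trimethyl-4-[(triethylsilyl)oxy]-4-{[(triethylsilyl)oxy]methyl}undeca-6,10-dienethioate F5. Dess–Martin oxidation gives S-tert-butyl (4S,6Z,8S)-10-bromo-2,6,8-trimethyl-3-oxo-4-[(triethylsilyl)oxy]-4-{[(triethylsilyl)oxy]methyl}undeca-6,10-dienethioate F6. A copper-free intermolecular Stille coupling of F6 with 29 (Pd2(dba)3, AsPh3, DMF, 60 °C, excess stannane possible) gives S-tert-butyl (4S,6Z,8S,11Z,13S)-13-hydroxy-2,6,8,12-tetramethyl-10-methylidene-3-oxo-4-[(triethylsilyl)oxy]-4-{[(triethylsilyl)oxy]methyl}pentadeca-6,11-dienethioate F7. AgOCOCF3 in toluene at high dilution activates the β-keto thioester (acylketene-type macrolactonisation) and the C13 hydroxyl closes the ring to 34.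

## Further compounds

F1 | step 6 | tert-butyl{[(2S)-2-methyl-4-(trimethylsilyl)pent-4-en-1-yl]oxy}diphenylsilane | CC(C)(C)[Si](c1ccccc1)(c1ccccc1)OC[C@@H](C)CC(=C)[Si](C)(C)C
F2 | step 6 | tert-butyl{[(2S)-4,5-dibromo-2-methyl-4-(trimethylsilyl)pentyl]oxy}diphenylsilane | CC(C)(C)[Si](c1ccccc1)(c1ccccc1)OC[C@@H](C)CC(Br)(CBr)[Si](C)(C)C
F3 | step 13 | {[(2R)-2-[(2Z,4S)-6-bromo-2,4-dimethylhepta-2,6-dien-1-yl]oxiran-2-yl]methoxy}triethylsilane | CC[Si](CC)(CC)OC[C@]1(CO1)C/C(C)=C\[C@@H](C)CC(Br)=C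
F4 | step 13 | (2R,4Z,6S)-8-bromo-2-hydroxy-4,6-dimethyl-2-{[(triethylsilyl)oxy]methyl}nona-4,8-dien-1-yl 2,2-dimethylpropanoate | CC[Si](CC)(CC)OC[C@](O)(COC(=O)C(C)(C)C)C/C(C)=C\[C@@H](C)CC(Br)=C
F5 | step 25 | S-tert-butyl (4S,6Z,8S)-10-bromo-3-hydroxy-2,6,8-trimethyl-4-[(triethylsilyl)oxy]-4-{[(triethylsilyl)oxy]methyl}undeca-6,10-dienethioate | CC(C)(C)SC(=O)C(C)C(O)[C@@](O[Si](CC)(CC)CC)(CO[Si](CC)(CC)CC)C/C(C)=C\[C@@H](C)CC(Br)=C
F6 | step 25 | S-tert-butyl (4S,6Z,8S)-10-bromo-2,6,8-trimethyl-3-oxo-4-[(triethylsilyl)oxy]-4-{[(triethylsilyl)oxy]methyl}undeca-6,10-dienethioate | CC(C)(C)SC(=O)C(C)C(=O)[C@@](O[Si](CC)(CC)CC)(CO[Si](CC)(CC)CC)C/C(C)=C\[C@@H](C)CC(Br)=C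
F7 | step 25 | S-tert-butyl (4S,6Z,8S,11Z,13S)-13-hydroxy-2,6,8,12-tetramethyl-10-methylidene-3-oxo-4-[(triethylsilyl)oxy]-4-{[(triethylsilyl)oxy]methyl}pentadeca-6,11-dienethioate | CC(C)(C)SC(=O)C(C)C(=O)[C@@](O[Si](CC)(CC)CC)(CO[Si](CC)(CC)CC)C/C(C)=C\[C@@H](C)CC(=C)/C=C(/C)[C@H](CC)O
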